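The charges put 0.20 M of starting material against 0.120 M of partner, so the partner is the limiting reagent, with room for 60.0% of target. Yet the east run shows 11.7% at its first reading, and its later readings fall from there.

| flask | starting material | partner | protic impurity | catalyst | temperature | remark | time |
|---|---|---|---|---|---|---|---|
| east | 0.20 M | 0.12 M | 0.020 M | 2.2 mM | 100 °C | run made earlier |  |
| north-east | 0.20 M | 0.12 M | 0.080 M | 2.2 mM | 122 °C | run made earlier |  |
| south | 0.20 M | 0.12 M | 0.040 M | 4.4 mM | 100 °C | run made earlier |  |
| blue | 0.20 M | 0.120 M | 0.0400 M | 2.2 mM | 130 °C |  | 25 h |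
| teal | 0.20 M | 0.120 M | 0.0400 M | 2.2 mM | 90 °C |  | 25 h |
| green | 0.20 M | 0.120 M | 0.0400 M | 2.2 mM |  | at 90 °C until 8.0 h, from then on at 130 °C | 25 h |
| violet | 0.20 M | 0.120 M | 0.0400 M | 2.2 mM | 110 °C |  | 25 h |

| run | time / h | target / % |
|---|---|---|
| east | 8.00 | 11.7 |
| east | 12.0 | 10.3 |
| east | 20.0 | 10.2 |
| east | 40.0 | 6.3 |
| east | 72.0 | 3.2 |
| east | 120 | 0.7 |
| north-east | 4.00 | 2.7 |
| north-east | 8.00 | 1.5 |
| north-east | 10.0 | 0.5 |
| north-east | 15.0 | 1.4 |
| north-east | 20.0 | 0.3 |
| north-east | 25.0 | 1.1 |
| south | 20.0 | 12.0 |
| south | 40.0 | 7.6 |
| south | 72.0 | 2.1 |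
| south | 96.0 | 2.0 |
| south | 120 | 2.1 |

(each reading ± 1 percentage point)

1. the flask with the highest amount of target, in percent of the starting material charged ("all alike" if they lie within 1.5 percentage points) (blue / teal / green / violet / all alike)
2. final target, as a percentage of the starting material charged, in blue
3. final target, as a percentage of the starting material charged, in teal
4. final target, as a percentage of the starting material charged, in green
5. final target, as a percentage of the starting material charged, in violet

- the numbers in the tables scatter by 1 percentage point (one standard deviation)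

The east and south runs look nearly the same. Both stand at 100 °C, but the south run has twice the catalyst and twice the protic impurity. Past its first reading, the east run reads as losing a roughly steady fraction of c(target) per hour, and a rate proportional to c(target) integrates to an exponential in time, an apparent first-order decay. Its loss constant is the logarithm of the ratio of two readings over the hours between them. From 10.2% at 20.0 h to 3.2% at 72.0 h, the reading is 0.0223 h⁻¹, a half-life of 31.1 h.

Applied to the south run from 12.0% at 20.0 h, this constant gives 7.68% at 40.0 h, and the reading is 7.6%. At 120 h it gives 1.29%, and the reading is 2.1%. The east run ends at 0.7%. On this reckoning both runs end low because the last 100 h hold 3.22 half-lives.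

The new flasks differ from each other in temperature. If the north-east run reached the east run's first reading, its fall to 2.7% in 4.00 h reads as a rough 0.367 h⁻¹ at 122 °C. The north-east run also holds 0.080 M of protic impurity against 0.020 M in the east run, so two settings differ between these constants, and the temperature slope below is rough. Taking the logarithm of the constant as straight in temperature, this reckoning gives teal's loss constant at 90 °C 0.00624 h⁻¹. Counted from the start of the flask and from the east run's first reading, this reckoning puts teal at 10.0%. It puts violet at 1.60%, less than teal. At 130 °C the constant comes to 1.01 h⁻¹, a half-life of 0.686 h. Green's 17.0 h there far exceed that half-life, so this reckoning leaves green hardly any of its target. Blue's 25 h at that temperature exceed it too.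

The forecast names teal, with blue 0.1%, teal 5%, green 0.2% and violet 1.3%, on the ground that “the target eventually goes to zero and only the rate matters”. Its teal stands lower than this reckoning's 10.0%.

The flask with the most target is teal, at 14.1% after 25.0 h. Violet gives 2.76%, green 0.00506% and blue 0%.

    starting material + partner ⇌ target (K = 40.0 M⁻¹, k = 3.00 M⁻¹ h⁻¹, Ea = 93.0 kJ mol⁻¹, ΔH = −49.0 kJ mol⁻¹)
    starting material + partner ⇌ isomer of the product (K = 17.0 M⁻¹, k = 1.70 M⁻¹ h⁻¹, Ea = 72.0 kJ mol⁻¹, ΔH = −29.0 kJ mol⁻¹)
    target + catalyst ⇌ isomer of the product + catalyst, rate k3*[catalyst]*[target] forward; the back reaction follows from the equilibrium constant (k = 130 M⁻¹ h⁻¹, Ea = 81.0 kJ mol⁻¹)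
    starting material + protic impurity → quenched substrate (k = 130 M⁻¹ h⁻¹, Ea = 68.0 kJ mol⁻¹)
    partner → decomposed reagent (k = 1.70 h⁻¹, Ea = 107 kJ mol⁻¹)
    2 partner → homo dimer (k = 0.790 M⁻¹ h⁻¹, Ea = 106 kJ mol⁻¹)
    (constants at 110 °C)

Teal stands 9.1 percentage points above the forecast. Green, still at 90 °C, already holds 14.3% at 8.00 h, more than the east run's first reading. Started from teal's end value, the loss constant 0.00624 h⁻¹ leaves 3.46% at 250 h, and teal then holds 3.94%.

The earlier runs and the new flask stem from a simulated flask with constants of no real substance, and the scatter is random.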